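The target is C2-symmetric about the C3–C3'' bond, so both aryl–carbonyl bonds C4–C4a and C4''–C4a'' of the two rings C are disconnected together. This leads back to an acyclic (2R,3R)-2,3-disubstituted succinic acid whose two arms are (S)-configured 4-methoxybenzylic aryl ethers. One double intramolecular Friedel–Crafts acylation closes both pyranone rings with all four stereocentres already in place. It exploits the phloroglucinol-type ring A: C4a is ortho to O1 and to the C5 methoxy group and para to O7, while a bulky silyl group on O7 shields C8. The stereocentres come from a catalyst-controlled double ketone reduction and a double Mitsunobu inversion.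

Key step: step 7

Remark: flavanone numbering (O1, C2, C3, C4, C4a, C5 to C8, C8a, doubly primed in the second half) is also used for the open-chain precursors. Ring A is the oxygenated benzo ring, ring B the 4-methoxyphenyl group, ring C the pyranone.

Step 1
Reactants: 1 4-methoxybenzoyl chloride; 2 tert-butyl acetate
Product: 3 tert-butyl 3-(4-methoxyphenyl)-3-oxopropanoate
Conditions: 2 (2.1 equiv), LiN(iPr)2 (2.1 equiv), THF, −78 °C; then 1, −78 to 0 °C; 1 M HCl
Reagents that add atoms: none
Why: Crossed Claisen-type acylation of an ester enolate, in which the lithium enolate of tert-butyl acetate does not self-condense at −78 °C, is acylated by the acid chloride, and the second equivalent of enolate deprotonates the β-keto ester so that it is not acylated again; no stereocentre is formed.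

Step 2
Reactants: 3 tert-butyl 3-(4-methoxyphenyl)-3-oxopropanoate (two molecules)
Product: 4 di-tert-butyl 2,3-bis(4-methoxybenzoyl)butanedioate (configurationally labile dl and meso forms)
Conditions: NaH, THF, 0 °C; I2 (0.5 equiv), 0 °C to rt
Reagents that add atoms: none
Why: Iodine-mediated oxidative homocoupling of the sodium enolate of a β-keto ester joins two α-carbons to give the C3–C3'' bond, and because both new centres stay enolisable their configuration is left open for the next step.

Step 3
Reactants: 4 di-tert-butyl 2,3-bis(4-methoxybenzoyl)butanedioate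
Product: 5 di-tert-butyl (2R,3R)-2,3-bis[(R)-hydroxy(4-methoxyphenyl)methyl]butanedioate (syn,syn-diol)
Conditions: RuCl(p-cymene)[(R,R)-TsDPEN] (2 mol %), HCO2H/Et3N (5:2), CH2Cl2, 30 °C
Reagents that add atoms: none
Why: Noyori–Ikariya asymmetric transfer hydrogenation with dynamic kinetic resolution of an α-substituted β-keto ester, in which triethylamine keeps C3 and C3'' epimerising through the enol, the (R,R)-catalyst delivers hydride to the same face of each aryl ketone to set both carbinols as R, the faster-reacting epimer gives the syn pair in each half so that the C2-symmetric syn,syn-diol should dominate, and the tert-butyl esters hold back lactonisation.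

Step 4
Reactants: 6 5-methoxyresorcinol
Product: 7 3-methoxy-5-[(triisopropylsilyl)oxy]phenol
Conditions: TIPSCl (1.0 equiv), imidazole, DMF, 0 °C to rt
Reagents that add atoms: triisopropylsilyl chloride (TIPSCl), CC(C)[Si](Cl)(C(C)C)C(C)C
Why: Statistical monosilylation of a symmetrical resorcinol, in which the two hydroxyl groups are equivalent, the first bulky silyl group slows the second silylation, and the monoether is separable from diol and bis-ether by chromatography; no stereocentre is involved.

Step 5
Reactants: 5 syn,syn-diol; 7 3-methoxy-5-[(triisopropylsilyl)oxy]phenol (two molecules enter)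
Product: 8 di-tert-butyl (2R,3R)-2,3-bis[(S)-(4-methoxyphenyl){3-methoxy-5-[(triisopropylsilyl)oxy]phenoxy}methyl]butanedioate
Conditions: 7 (3 equiv), PPh3 (3 equiv), DIAD (3 equiv), toluene, −20 °C to rt
Reagents that add atoms: none
Why: Double Mitsunobu etherification, an SN2 displacement of each oxyphosphonium carbinol by the phenoxide with inversion (R to S) that turns both syn pairs into the anti pairs mapping onto 2,3-trans flavanones, while excess reagent activates both carbinols at once so that neither acts as an internal nucleophile and the non-polar solvent and low temperature disfavour ionisation.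

Step 6
Reactants: 8 bis(aryl ether) di-tert-butyl ester
Product: 10 (2R,3R)-2,3-bis[(S)-(4-methoxyphenyl){3-methoxy-5-[(triisopropylsilyl)oxy]phenoxy}methyl]butanedioic acid, via bis(trimethylsilyl) ester 9 (not isolated)
Conditions: TMSOTf (4 equiv), 2,6-lutidine (6 equiv), CH2Cl2, 0 °C; pH 5 aqueous buffer
Reagents that add atoms: none
Why: Silyl triflate mediated cleavage of tert-butyl esters, in which O-silylation of each ester carbonyl triggers loss of the tert-butyl cation that lutidine converts into isobutene, so the acids are unmasked without free Brønsted acid or base and the acid-labile benzylic aryl ethers, the base-labile β-aryloxy carbonyl units, the aryl silyl ethers and all four stereocentres should stay untouched.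

Step 7
Reactants: 10 bis(aryl ether) succinic acid
Product: 13 (2S,2''S,3R,3''R)-5,5''-dimethoxy-2,2''-bis(4-methoxyphenyl)-7,7''-bis[(triisopropylsilyl)oxy]-3,3''-bichroman-4,4''-dione, via trans-succinic anhydride 11 (not isolated), via half-closed mixed anhydride 12 (not isolated)
Conditions: (CF3CO)2O (5 equiv), CH2Cl2 (0.02 M), −10 °C to rt; aq NaHCO3
Reagents that add atoms: none
Why: Mechanism: (CF3CO)2O dehydrates the diacid to the trans-anhydride 11, the liberated CF3CO2H activates it, C4a of one ring A attacks C4 and rearomatises, the freed C4'' acid is re-activated as the mixed anhydride 12, and the second ring A repeats the process. The closest known reaction type is the intramolecular Friedel–Crafts acylation of 3-aryloxypropanoic acids to chroman-4-ones, whose double form is known from 2,3-diarylsuccinic acids. Each ring C closes in a 6-exo-trig mode at the acyl carbon, the six ring atoms being O1, C2, C3, C4, C4a and C8a. No stereocentre is created: C2 and C2'' are spectators, C3 and C3'' keep the anti relationship set in step 5, and any epimer formed through the enol would drain to the diequatorial 2,3-trans arrangement dictated by C2. The step needs attack at C4a rather than C8 and acylation faster than heterolysis of the C2–O1 bond: C4a lies between O1 and the small methoxy group and para to the silyloxy donor, C8 is walled in by the triisopropylsilyl group and the branched benzylic ether, and C6 cannot reach the acyl carbon. The threefold oxygen activation of ring A lets the closure run in a dilute, weakly acidic medium at or below room temperature, where the benzylic aryl ether should survive.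

Step 8
Reactants: 13 bis(silyl ether) of the biflavanone
Product: 14 4',4''',5,5''-tetramethylchamaejasmin, (2S,2''S,3R,3''R)
Conditions: TBAF/AcOH (1:1, 2.5 equiv), THF, 0 °C
Reagents that add atoms: none
Why: Fluoride-induced cleavage of the two aryl silyl ethers, which are activated as leaving groups by the para carbonyl group, while acetic acid protonates the phenoxide at once and keeps the medium too weakly basic for enolisation at C3 or retro-oxa-Michael opening of ring C, so the four stereocentres are retained.

Compound list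
1 | 4-methoxybenzoyl chloride | COc1ccc(cc1)C(Cl)=O | starting material
2 | tert-butyl acetate | CC(=O)OC(C)(C)C | starting material
3 | tert-butyl 3-(4-methoxyphenyl)-3-oxopropanoate | COc1ccc(cc1)C(=O)CC(=O)OC(C)(C)C | intermediate
4 | di-tert-butyl 2,3-bis(4-methoxybenzoyl)butanedioate (labile centres, drawn flat) | COc1ccc(cc1)C(=O)C(C(=O)OC(C)(C)C)C(C(=O)OC(C)(C)C)C(=O)c1ccc(OC)cc1 | intermediate
5 | di-tert-butyl (2R,3R)-2,3-bis[(R)-hydroxy(4-methoxyphenyl)methyl]butanedioate | COc1ccc(cc1)[C@H](O)[C@H](C(=O)OC(C)(C)C)[C@@H](C(=O)OC(C)(C)C)[C@@H](O)c1ccc(OC)cc1 | intermediate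
6 | 5-methoxyresorcinol | COc1cc(O)cc(O)c1 | starting material
7 | 3-methoxy-5-[(triisopropylsilyl)oxy]phenol | COc1cc(O)cc(O[Si](C(C)C)(C(C)C)C(C)C)c1 | intermediate
8 | di-tert-butyl (2R,3R)-2,3-bis[(S)-(4-methoxyphenyl){3-methoxy-5-[(triisopropylsilyl)oxy]phenoxy}methyl]butanedioate | COc1ccc(cc1)[C@@H](Oc1cc(OC)cc(O[Si](C(C)C)(C(C)C)C(C)C)c1)[C@H](C(=O)OC(C)(C)C)[C@@H](C(=O)OC(C)(C)C)[C@H](Oc1cc(OC)cc(O[Si](C(C)C)(C(C)C)C(C)C)c1)c1ccc(OC)cc1 | intermediate
9 | bis(trimethylsilyl) ester of 10 | COc1ccc(cc1)[C@@H](Oc1cc(OC)cc(O[Si](C(C)C)(C(C)C)C(C)C)c1)[C@H](C(=O)O[Si](C)(C)C)[C@@H](C(=O)O[Si](C)(C)C)[C@H](Oc1cc(OC)cc(O[Si](C(C)C)(C(C)C)C(C)C)c1)c1ccc(OC)cc1 | intermediate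
10 | (2R,3R)-2,3-bis[(S)-(4-methoxyphenyl){3-methoxy-5-[(triisopropylsilyl)oxy]phenoxy}methyl]butanedioic acid | COc1ccc(cc1)[C@@H](Oc1cc(OC)cc(O[Si](C(C)C)(C(C)C)C(C)C)c1)[C@H](C(=O)O)[C@@H](C(=O)O)[C@H](Oc1cc(OC)cc(O[Si](C(C)C)(C(C)C)C(C)C)c1)c1ccc(OC)cc1 | intermediate
11 | (3R,4R)-3,4-disubstituted oxolane-2,5-dione (trans-anhydride of 10) | COc1ccc(cc1)[C@@H](Oc1cc(OC)cc(O[Si](C(C)C)(C(C)C)C(C)C)c1)[C@@H]1C(=O)OC(=O)[C@H]1[C@H](Oc1cc(OC)cc(O[Si](C(C)C)(C(C)C)C(C)C)c1)c1ccc(OC)cc1 | intermediate
12 | half-closed flavanone acid as its mixed trifluoroacetic anhydride | COc1ccc([C@@H](Oc2cc(O[Si](C(C)C)(C(C)C)C(C)C)cc(OC)c2)[C@H](C(=O)OC(=O)C(F)(F)F)[C@H]2C(=O)c3c(OC)cc(O[Si](C(C)C)(C(C)C)C(C)C)cc3O[C@@H]2c2ccc(OC)cc2)cc1 | intermediate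
13 | (2S,2''S,3R,3''R)-7,7''-bis-O-triisopropylsilyl ether of 14 | COc1ccc([C@H]2Oc3cc(O[Si](C(C)C)(C(C)C)C(C)C)cc(OC)c3C(=O)[C@@H]2[C@H]2C(=O)c3c(OC)cc(O[Si](C(C)C)(C(C)C)C(C)C)cc3O[C@@H]2c2ccc(OC)cc2)cc1 | intermediate
14 | 4',4''',5,5''-tetramethylchamaejasmin | COc1ccc([C@H]2Oc3cc(O)cc(OC)c3C(=O)[C@@H]2[C@H]2C(=O)c3c(OC)cc(O)cc3O[C@@H]2c2ccc(OC)cc2)cc1 | target

Total steps: 8. Longest linear sequence: 7 steps (1, 2, 3, 5, 6, 7, 8).

Steps most likely to fail

1. Step 5.
- **What may go wrong:** the activated anisyl carbinol may ionise instead of being displaced, so that inversion is incomplete. The neighbouring carbinol or the distal ester carbonyl may capture the activated centre intramolecularly. The hydrazide base may remove H3, so that dehydration takes over.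
- **Fallback:** the etherification is moved to a monomer that has a less crowded carbinol and no internal nucleophile, and the C3–C3'' bond is made last. It sets out from 3. Transfer hydrogenation under the conditions of step 3 gives tert-butyl (R)-3-hydroxy-3-(4-methoxyphenyl)propanoate F1. Mitsunobu etherification with 7 gives tert-butyl (S)-3-(4-methoxyphenyl)-3-{3-methoxy-5-[(triisopropylsilyl)oxy]phenoxy}propanoate F2. TMSOTf and 2,6-lutidine give (S)-3-(4-methoxyphenyl)-3-{3-methoxy-5-[(triisopropylsilyl)oxy]phenoxy}propanoic acid F3. (CF3CO)2O closes the C4–C4a bond to (S)-5-methoxy-2-(4-methoxyphenyl)-7-[(triisopropylsilyl)oxy]chroman-4-one F4. Oxidative coupling of its lithium enolate (LiN(iPr)2, THF, −78 °C; CuCl2, DMF) joins two homochiral halves, each anti to its C2 aryl group. The route is rejoined at 13.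

2. Step 7.
- **What may go wrong:** the C2–O1 bond may undergo heterolysis in the acidic medium, with loss of configuration at C2, elimination or C-alkylation of ring A. Attack may occur at C8 in place of C4a. Ring A may be trifluoroacetylated intermolecularly. The reaction may stall after the first closure.
- **Fallback:** an aprotic, buffered Vilsmeier–Haack-type closure replaces the protic acylation. It sets out from 10. Coupling with pyrrolidine (EDC·HCl, HOBt, CH2Cl2) gives the bis(pyrrolidine amide) F5. Tf2O and 2-fluoropyridine (CH2Cl2, −78 to 0 °C) turn each amide into an O-triflyl iminium ion that ring A attacks at C4a, giving the cyclised bis(iminium) ditriflate F6. Aqueous NaHCO3 hydrolyses both iminium groups, C3 and C3'' settle trans to the C2 aryl groups, and the route is rejoined at 13.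

3. Step 3.
- **What may go wrong:** hydride transfer to two hindered, electron-rich aryl ketones may be slow. The half-reduced stage may cyclise onto the remaining ketone and then dehydrate. The syn preference in the dynamic kinetic resolution may be insufficient. Slow lactonisation may occur in the acidic medium.
- **Fallback:** the carbinol centres are set before the C3–C3'' bond exists. It sets out from 3. Transfer hydrogenation of the unhindered monomer gives tert-butyl (R)-3-hydroxy-3-(4-methoxyphenyl)propanoate F1, as in the first fallback. TBSCl and imidazole give tert-butyl (R)-3-[(tert-butyldimethylsilyl)oxy]-3-(4-methoxyphenyl)propanoate F7. Oxidative coupling of its lithium enolate (LiN(iPr)2, THF, −78 °C; CuBr2) gives the bis(tert-butyldimethylsilyl) ether of the syn,syn-diol F8 after separation from its C3 epimers. HF·pyridine in THF then brings the route back at 5.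

Further compounds
F1 | step 5 | tert-butyl (R)-3-hydroxy-3-(4-methoxyphenyl)propanoate | COc1ccc(cc1)[C@H](O)CC(=O)OC(C)(C)C
F2 | step 5 | tert-butyl (S)-3-(4-methoxyphenyl)-3-{3-methoxy-5-[(triisopropylsilyl)oxy]phenoxy}propanoate | COc1ccc(cc1)[C@@H](Oc1cc(OC)cc(O[Si](C(C)C)(C(C)C)C(C)C)c1)CC(=O)OC(C)(C)C
F3 | step 5 | (S)-3-(4-methoxyphenyl)-3-{3-methoxy-5-[(triisopropylsilyl)oxy]phenoxy}propanoic acid | COc1ccc(cc1)[C@@H](Oc1cc(OC)cc(O[Si](C(C)C)(C(C)C)C(C)C)c1)CC(=O)O
F4 | step 5 | (S)-5-methoxy-2-(4-methoxyphenyl)-7-[(triisopropylsilyl)oxy]chroman-4-one | COc1ccc([C@H]2Oc3cc(O[Si](C(C)C)(C(C)C)C(C)C)cc(OC)c3C(=O)C2)cc1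
F5 | step 7 | bis(pyrrolidine amide) of 10 | COc1ccc(cc1)[C@@H](Oc1cc(OC)cc(O[Si](C(C)C)(C(C)C)C(C)C)c1)[C@H](C(=O)N1CCCC1)[C@@H](C(=O)N1CCCC1)[C@H](Oc1cc(OC)cc(O[Si](C(C)C)(C(C)C)C(C)C)c1)c1ccc(OC)cc1
F6 | step 7 | cyclised bis(iminium) ditriflate | COc1ccc([C@H]2Oc3cc(O[Si](C(C)C)(C(C)C)C(C)C)cc(OC)c3C(=[N+]4CCCC4)[C@@H]2[C@H]2C(=[N+]4CCCC4)c3c(OC)cc(O[Si](C(C)C)(C(C)C)C(C)C)cc3O[C@@H]2c2ccc(OC)cc2)cc1.[O-]S(=O)(=O)C(F)(F)F.[O-]S(=O)(=O)C(F)(F)F
F7 | step 3 | tert-butyl (R)-3-[(tert-butyldimethylsilyl)oxy]-3-(4-methoxyphenyl)propanoate | COc1ccc(cc1)[C@H](O[Si](C)(C)C(C)(C)C)CC(=O)OC(C)(C)C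
F8 | step 3 | bis(tert-butyldimethylsilyl) ether of 5 | COc1ccc(cc1)[C@H](O[Si](C)(C)C(C)(C)C)[C@H](C(=O)OC(C)(C)C)[C@@H](C(=O)OC(C)(C)C)[C@@H](O[Si](C)(C)C(C)(C)C)c1ccc(OC)cc1
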